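**Retrosynthetic overview**
1. The strategy rests on the phenylcoumaran. Cβ of the ring C (syringyl) propanoid is bonded to the carbon of ring D ortho to its phenol oxygen (C3–C3a), and the benzylic carbon of ring C is bonded to that oxygen (O1–C2). Both bonds are cut together, leading back to an N-sinapoyl oxazolidinone and 4-bromo-2-methoxyphenol (oxidative β–5 cross-coupling with quinone methide trapping).
2. The dihydrofuran is the only ring formed in the route (step 4). Rings A to D are bought as arenes.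
3. Both erythro β-aryl ether units are cut at C7–C8 and C7'–C8'. An Evans syn aldol of an aryloxyacetyl imide sets C8 or C8', and Mitsunobu inversion of the carbinol then turns threo into erythro.
4. The route is convergent: a ring A–ring B aldehyde (from vanillin and 4-bromo-2,6-dimethoxyphenol) meets the glycolyl imide of the ring C phenol in the second aldol.
5. The ring D bromine blocks the para position during the coupling. It later becomes the propenal by a Heck reaction with a Weinreb acrylamide and i-Bu2AlH, and fluoride removes all silyl groups last.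

Key step: step 4

Assumption: the sinapoyl imide radical is taken to couple through its s-cis, carbonyl-opposed rotamer (the rotamer in which boron enolates of such imides react), and the auxiliary enantiomer to be the one that exposes the Cβ face leading to the (2R,3R) imide. The sense is to be checked by X-ray analysis of the coupled imide (bromine and the known auxiliary centre serve as references).

Labels: ring A is the terminal guaiacyl ring (side chain C7–C8–C9). Ring B is the middle syringyl ring (C7'–C8'–C9'). Ring C is the syringyl ring on C2. Ring D is the benzo ring of the phenylcoumaran (O1, C2, C3, C3a to C7a; C3 bears CH2OH).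

**Route**

Step 1
Reactants: 1 sinapic acid
Product: 3 (E)-3-[4-(tert-butyldimethylsilyloxy)-3,5-dimethoxyphenyl]acrylic acid, via bis-silylated sinapate 2 (not isolated)
Conditions: TBSCl (2.5 equiv), imidazole (5 equiv), DMF, rt; crude 2 in AcOH–THF–H2O (3:1:1), rt
Reagents that add atoms: tert-butyldimethylsilyl chloride, CC(C)(C)[Si](C)(C)Cl
Why: Silyl protection: both acidic OH groups are silylated and the much more labile silyl ester is then hydrolysed selectively, so that the phenol stays masked during the acylation of step 2.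

Step 2
Reactants: 3 silylated sinapic acid; 4 4-benzyl-2-oxazolidinone of the enantiomeric series that gives the (2R,3R) imide in step 4
Product: 6 4-benzyl-3-{(E)-3-[4-(tert-butyldimethylsilyloxy)-3,5-dimethoxyphenyl]acryloyl}oxazolidin-2-one, via mixed pivalic anhydride 5 (not isolated)
Conditions: PivCl (1.05 equiv), Et3N (2.5 equiv), THF, −20 °C; then LiCl (1.2 equiv), 4, −20 °C → rt
Reagents that add atoms: pivaloyl chloride, CC(C)(C)C(=O)Cl (its acyl group stands in 5 only)
Why: N-Acylation of an oxazolidinone by the mixed-anhydride method: the LiCl/Et3N-activated carbamate attacks the unhindered cinnamoyl carbonyl of 5 and not the pivaloyl one, and neither the E alkene nor the auxiliary centre is touched.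

Step 3
Reactants: 6 silylated imide
Product: 7 4-benzyl-3-[(E)-3-(4-hydroxy-3,5-dimethoxyphenyl)acryloyl]oxazolidin-2-one (N-sinapoyl imide)
Conditions: Bu4NF (1.1 equiv), AcOH (1.2 equiv), THF, 0 °C
Reagents that add atoms: none
Why: Fluoride cleavage of an aryl silyl ether is fast at 0 °C, and the acetic acid buffer protects the imide from basic fluoride and phenoxide.

Step 4
Reactants: 7 N-sinapoyl imide; 8 4-bromo-2-methoxyphenol
Product: 11 4-benzyl-3-{[(2R,3R)-5-bromo-2-(4-hydroxy-3,5-dimethoxyphenyl)-7-methoxy-2,3-dihydrobenzofuran-3-yl]carbonyl}oxazolidin-2-one (trans phenylcoumaran imide), via dienone quinone methide 9 (not isolated), via phenol quinone methide 10 (not isolated)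
Conditions: 8 (5 equiv), Ag2O (2.5 equiv, in portions), 4 Å molecular sieves, dry CH2Cl2, Ar, dark, rt; 7 in CH2Cl2 added by syringe pump over 10 h; chromatography, then crystallisation of the wanted trans diastereomer
Reagents that add atoms: none
Why: Proposed new method: Ag2O (monovalent silver) removes one electron and one proton from each phenol; the sinapoyl radical (spin at Cβ) and the bromoguaiacyl radical (spin at its free ortho carbon) combine to form C3–C3a (9), the ring D dienone tautomerises to the phenol (10), and this phenol adds to the methide carbon of the ring C quinone methide to form O1–C2. The closest known reaction type is the Ag2O or peroxidase/H2O2 dehydrodimerisation of ferulate esters and of chiral feruloyl amides and imides to trans phenylcoumarans, where both partners are the same phenol and induction is modest, whereas a two-component version under auxiliary control has not been described. The dihydrofuran closes by a 5-exo-trig oxa-conjugate addition driven by rearomatisation of ring C. C3 is set in the radical combination by the oxazolidinone, whose benzyl group covers one face of Cβ in the s-cis, carbonyl-opposed rotamer, and C2 is set by C3, because the phenol adds anti to the bulky acyl group and the addition is reversible towards the more stable trans ring; the two trans products are diastereomers through the auxiliary and are separable, so 11 goes on as a single isomer. Cross-coupling must beat β–β coupling of 7 and 5–5 or 4–O–5 coupling of 8: the two methoxy groups of 7 exclude a β–5 homodimer, slow addition of 7 into a fivefold excess of 8 keeps the longer-lived sinapoyl radical dilute among guaiacyl radicals, and the dry, non-nucleophilic medium leaves β–O–4 adducts without a trap while the β–5 adduct carries its own. The bromine closes the para carbon of 8 to coupling, and portionwise oxidant limits further oxidation of the free syringyl phenol of 11.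

Step 5
Reactants: 11 trans phenylcoumaran imide
Product: 12 4-[(2R,3S)-5-bromo-3-(hydroxymethyl)-7-methoxy-2,3-dihydrobenzofuran-2-yl]-2,6-dimethoxyphenol
Conditions: LiBH4 (3 equiv), MeOH (3 equiv), THF, 0 °C; aq NH4Cl
Reagents that add atoms: none
Why: Reductive cleavage of the N-acyl oxazolidinone (hydride attack at the exocyclic carbonyl, LiBH4/MeOH being suited to α-branched imides) should give the primary alcohol and return the auxiliary without a base that could epimerise C3 or open O1–C2, and the aryl bromide is inert.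

Step 6
Reactants: 13 (R)-4-benzyl-2-oxazolidinone; 14 bromoacetyl bromide
Product: 16 (R)-4-benzyl-3-(bromoacetyl)oxazolidin-2-one, via lithium salt 15 (not isolated)
Conditions: n-BuLi (1.0 equiv), THF, −78 °C; then 14 (1.1 equiv), −78 → 0 °C
Reagents that add atoms: n-butyllithium, [Li]CCCC (its lithium stands in 15 only)
Why: N-Acylation of the lithiated oxazolidinone 15 with an acid bromide, which at −78 °C is much faster than displacement of the α-bromide, is the standard entry to haloacetyl imides.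

Step 7
Reactants: 12 phenylcoumaran phenol; 16 bromoacetyl imide
Product: 17 (R)-4-benzyl-3-({4-[(2R,3S)-5-bromo-3-(hydroxymethyl)-7-methoxy-2,3-dihydrobenzofuran-2-yl]-2,6-dimethoxyphenoxy}acetyl)oxazolidin-2-one
Conditions: K2CO3 (1.5 equiv), acetone, rt
Reagents that add atoms: none
Why: Williamson ether synthesis: K2CO3 deprotonates only the phenol, and the phenoxide displaces the carbonyl-activated primary bromide by SN2 faster than it can attack the imide, so the primary alcohol needs no protection and the glycolyl unit arrives with its auxiliary.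

Step 8
Reactants: 17 glycolyl imide alcohol
Product: 18 the tert-butyldimethylsilyl ether of 17 at the C3 hydroxymethyl group
Conditions: TBSCl (1.3 equiv), imidazole (2.5 equiv), CH2Cl2, rt
Reagents that add atoms: tert-butyldimethylsilyl chloride, CC(C)(C)[Si](C)(C)Cl
Why: Standard silylation of the only free hydroxyl group, which would otherwise consume Bu2BOTf in step 18.

Step 9
Reactants: 19 4-bromo-2,6-dimethoxyphenol; 16 bromoacetyl imide
Product: 20 (R)-4-benzyl-3-[(4-bromo-2,6-dimethoxyphenoxy)acetyl]oxazolidin-2-one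
Conditions: K2CO3 (1.5 equiv), acetone, rt
Reagents that add atoms: none
Why: Williamson ether synthesis as in step 7, here on a simple hindered phenol whose bromine is the masked formyl group of ring B.

Step 10
Reactants: 21 vanillin
Product: 22 3-methoxy-4-(triisopropylsilyloxy)benzaldehyde
Conditions: TIPSCl (1.2 equiv), imidazole (2.5 equiv), DMF, rt
Reagents that add atoms: triisopropylsilyl chloride, CC(C)[Si](Cl)(C(C)C)C(C)C
Why: Silyl protection of the phenol; TIPS is chosen because its aryl ether withstands LiBH4, i-Bu2AlH and n-BuLi and because a silyloxy group is a weaker donor than an alkoxy group, which disfavours ionisation at C7 in step 14.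

Step 11
Reactants: 20 ring B glycolyl imide; 22 silylated vanillin
Product: 24 (R)-4-benzyl-3-{(2R,3S)-2-(4-bromo-2,6-dimethoxyphenoxy)-3-hydroxy-3-[3-methoxy-4-(triisopropylsilyloxy)phenyl]propanoyl}oxazolidin-2-one, via Z boron enolate 23 (not isolated)
Conditions: Bu2BOTf (1.2 equiv), Et3N (1.4 equiv), CH2Cl2, −78 → 0 °C; 22, −78 → 0 °C; pH 7 buffer, MeOH, 30% H2O2, 0 °C
Reagents that add atoms: dibutylboron triflate, CCCCB(CCCC)OS(=O)(=O)C(F)(F)F (its boryl group stands in 23 only)
Why: Evans syn aldol reaction, known for aryloxyacetyl imides and aromatic aldehydes: Z boron enolate 23 reacts through a closed Zimmerman–Traxler chair on the enolate face away from the benzyl group, so the (R)-auxiliary sets C8 (2R in the imide) and C7 (3S) in the syn, that is threo, relationship.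

Step 12
Reactants: 24 aldol adduct
Product: 25 (1S,2S)-2-(4-bromo-2,6-dimethoxyphenoxy)-1-[3-methoxy-4-(triisopropylsilyloxy)phenyl]propane-1,3-diol (threo)
Conditions: LiBH4 (2.5 equiv), MeOH (2.5 equiv), THF, 0 °C; aq NH4Cl
Reagents that add atoms: none
Why: Reductive cleavage of the N-acyl oxazolidinone with LiBH4 touches neither stereocentre (the C8 descriptor changes from R to S only through the priority change), and the aryl bromide and silyl ether are inert.

Step 13
Reactants: 25 threo diol
Product: 26 (1S,2S)-2-(4-bromo-2,6-dimethoxyphenoxy)-3-(tert-butyldimethylsilyloxy)-1-[3-methoxy-4-(triisopropylsilyloxy)phenyl]propan-1-ol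
Conditions: TBSCl (1.1 equiv), imidazole (2 equiv), CH2Cl2, 0 °C
Reagents that add atoms: tert-butyldimethylsilyl chloride, CC(C)(C)[Si](C)(C)Cl
Why: Steric differentiation in silylation: the primary hydroxyl reacts well before the hindered secondary benzylic one.

Step 14
Reactants: 26 threo alcohol
Product: 27 (1R,2S)-2-(4-bromo-2,6-dimethoxyphenoxy)-3-(tert-butyldimethylsilyloxy)-1-[3-methoxy-4-(triisopropylsilyloxy)phenyl]propyl 4-nitrobenzoate (erythro)
Conditions: 4-nitrobenzoic acid (2 equiv), PPh3 (2 equiv), DIAD (2 equiv), toluene, −20 → 0 °C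
Reagents that add atoms: 4-nitrobenzoic acid, O=C(O)c1ccc(cc1)[N+](=O)[O-]
Why: Mitsunobu reaction: 4-nitrobenzoate displaces the oxyphosphonium group by SN2 with inversion, turning C7 from S to R and threo into erythro, as known for β-aryl ether lignin models, while the non-polar solvent and low temperature hold back ionisation.

Step 15
Reactants: 27 erythro 4-nitrobenzoate
Product: 28 (1R,2S)-2-(4-bromo-2,6-dimethoxyphenoxy)-3-(tert-butyldimethylsilyloxy)-1-[3-methoxy-4-(triisopropylsilyloxy)phenyl]propan-1-ol (erythro)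
Conditions: i-Bu2AlH (4 equiv), CH2Cl2, −78 °C; aq potassium sodium tartrate
Reagents that add atoms: none
Why: Reductive ester cleavage with i-Bu2AlH breaks the acyl–oxygen bond, so C7 keeps its configuration, and being non-basic it leaves the aryl silyl ether in place, which rules out expulsion of the benzoate through a ring A quinone methide.

Step 16
Reactants: 28 erythro alcohol
Product: 29 the C7 tert-butyldimethylsilyl ether of 28 ((1R,2S), ring B bromide)
Conditions: TBSOTf (1.3 equiv), 2,6-lutidine (2 equiv), CH2Cl2, −78 → 0 °C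
Reagents that add atoms: tert-butyldimethylsilyl triflate, CC(C)(C)[Si](C)(C)OS(=O)(=O)C(F)(F)F
Why: Silylation of the hindered secondary alcohol with the silyl triflate and a non-nucleophilic base removes the last acidic proton before the lithiation.

Step 17
Reactants: 29 ring B bromide
Product: 31 4-({(1R,2S)-1,3-bis(tert-butyldimethylsilyloxy)-1-[3-methoxy-4-(triisopropylsilyloxy)phenyl]propan-2-yl}oxy)-3,5-dimethoxybenzaldehyde (ring A–ring B aldehyde), via aryllithium 30 (not isolated)
Conditions: n-BuLi (1.1 equiv), THF, −78 °C, 15 min; DMF (5 equiv), −78 → 0 °C; H2O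
Reagents that add atoms: N,N-dimethylformamide, CN(C)C=O; n-butyllithium, [Li]CCCC (its lithium stands in 30 only)
Why: Bromine–lithium exchange followed by formylation with DMF: exchange at −78 °C is faster than any deprotonation, and silyl and aryl ethers are inert to aryllithium 30.

Step 18
Reactants: 18 ring C glycolyl imide; 31 ring A–ring B aldehyde
Product: 33 syn aldol adduct joining all four rings ((2R,3S) at the new C8' and C7' of the propanoyl imide; C7'–OH free; (R)-auxiliary on C9'), via Z boron enolate 32 (not isolated)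
Conditions: 18, Bu2BOTf (1.2 equiv), Et3N (1.4 equiv), CH2Cl2, −78 → 0 °C; 31, −78 → 0 °C; pH 7 buffer, MeOH, 30% H2O2, 0 °C
Reagents that add atoms: dibutylboron triflate, CCCCB(CCCC)OS(=O)(=O)C(F)(F)F (its boryl group stands in 32 only)
Why: Evans syn aldol reaction as in step 11: the (R)-auxiliary of Z boron enolate 32 controls the enolate face and the chair transition state controls the syn relationship, giving C8' (2R in the imide) and C7' (3S), while the stereocentres of both partners are too remote to interfere.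

Step 19
Reactants: 33 aldol adduct
Product: 34 (7'S,8'S)-7',9'-diol (threo at the new unit)
Conditions: LiBH4 (2.5 equiv), MeOH (2.5 equiv), THF, 0 °C; aq NH4Cl
Reagents that add atoms: none
Why: Reductive cleavage of the N-acyl oxazolidinone with LiBH4 leaves all stereocentres, the silyl ethers and the aryl bromide untouched.

Step 20
Reactants: 34 threo diol
Product: 35 the C9' tert-butyldimethylsilyl ether of 34 (C7'–OH free, 7'S,8'S)
Conditions: TBSCl (1.1 equiv), imidazole (2 equiv), CH2Cl2, 0 °C
Reagents that add atoms: tert-butyldimethylsilyl chloride, CC(C)(C)[Si](C)(C)Cl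
Why: Selective silylation of the primary over the hindered secondary benzylic hydroxyl on steric grounds.

Step 21
Reactants: 35 threo alcohol
Product: 36 (7'R,8'S)-7'-O-(4-nitrobenzoyl) ester (erythro at both units)
Conditions: 4-nitrobenzoic acid (2.5 equiv), PPh3 (2.5 equiv), DIAD (2.5 equiv), toluene, −20 → 0 °C
Reagents that add atoms: 4-nitrobenzoic acid, O=C(O)c1ccc(cc1)[N+](=O)[O-]
Why: Mitsunobu reaction with SN2 inversion turns C7' from S to R, and the twisted 4-alkoxy group between two methoxy groups makes ring B a poor cation stabiliser, which favours clean displacement.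

Step 22
Reactants: 36 ring D bromide; 37 N-methoxy-N-methylacrylamide
Product: 38 (E)-N-methoxy-N-methyl-3-(ring D C5)acrylamide derived from 36
Conditions: Pd(P(t-Bu)3)2 (5 mol %), Cy2NMe (1.5 equiv), 37 (2 equiv), toluene, 50 °C
Reagents that add atoms: none
Why: Mizoroki–Heck reaction: the electron-rich, bulky phosphine lets zerovalent palladium insert into the electron-rich aryl bromide at mild temperature, syn insertion of the acrylamide and syn β-hydride elimination give the E alkene, and the hindered amine base spares the aryl silyl ether and benzylic ester that carbonate or acetate bases would endanger.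

Step 23
Reactants: 38 Weinreb acrylamide
Product: 39 silyl-protected target: (E)-propenal on ring D, C7'–OH free, TBS on O7, O9, O9' and the C3 hydroxymethyl oxygen, TIPS on the ring A phenol
Conditions: i-Bu2AlH (5 equiv), CH2Cl2, −78 °C; aq potassium sodium tartrate
Reagents that add atoms: none
Why: Weinreb amide reduction: i-Bu2AlH stops at the aldehyde oxidation level until work-up, and the same reagent cleaves the 4-nitrobenzoate at its acyl–oxygen bond with retention at C7', so the enal is released only after the hydride is destroyed.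

Step 24
Reactants: 39 silyl-protected target
Product: 40 CNP0192639.1
Conditions: Bu4NF (8 equiv), AcOH (8 equiv), THF, 0 °C → rt
Reagents that add atoms: none
Why: Global fluoride desilylation; the acetic acid buffer keeps the ring A phenol protonated, so that neither quinone methide formation at C7 nor base damage to the enal should occur, and no stereocentre is touched.

**Compound list**
1 | sinapic acid | COc1cc(/C=C/C(=O)O)cc(OC)c1O | starting material
2 | tert-butyldimethylsilyl (E)-3-[4-(tert-butyldimethylsilyloxy)-3,5-dimethoxyphenyl]acrylate | COc1cc(/C=C/C(=O)O[Si](C)(C)C(C)(C)C)cc(OC)c1O[Si](C)(C)C(C)(C)C | intermediate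
3 | (E)-3-[4-(tert-butyldimethylsilyloxy)-3,5-dimethoxyphenyl]acrylic acid | COc1cc(/C=C/C(=O)O)cc(OC)c1O[Si](C)(C)C(C)(C)C | intermediate
4 | 4-benzyl-2-oxazolidinone (one enantiomer, drawn without its configuration here and in 6, 7 and 9 to 11) | O=C1NC(Cc2ccccc2)CO1 | starting material
5 | mixed anhydride of 3 and pivalic acid | COc1cc(/C=C/C(=O)OC(=O)C(C)(C)C)cc(OC)c1O[Si](C)(C)C(C)(C)C | intermediate
6 | 4-benzyl-3-{(E)-3-[4-(tert-butyldimethylsilyloxy)-3,5-dimethoxyphenyl]acryloyl}oxazolidin-2-one | O=C(/C=C/c1cc(OC)c(O[Si](C)(C)C(C)(C)C)c(OC)c1)N1C(=O)OCC1Cc1ccccc1 | intermediate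
7 | 4-benzyl-3-sinapoyl-2-oxazolidinone | O=C(/C=C/c1cc(OC)c(O)c(OC)c1)N1C(=O)OCC1Cc1ccccc1 | intermediate
8 | 4-bromo-2-methoxyphenol | COc1cc(Br)ccc1O | starting material
9 | Cβ–ortho-carbon adduct: ring C p-quinone methide, ring D 6-substituted 4-bromo-2-methoxycyclohexa-2,4-dienone (ring carbon unassigned, Cβ as C3 of 11) | O=C1C(OC)=CC(Br)=CC1[C@H](C=C1C=C(OC)C(=O)C(OC)=C1)C(=O)N1C(=O)OCC1Cc1ccccc1 | intermediate
10 | phenol tautomer of 9, (S) at Cβ, ring C still a p-quinone methide | COc1cc(Br)cc([C@H](C=C2C=C(OC)C(=O)C(OC)=C2)C(=O)N2C(=O)OCC2Cc2ccccc2)c1O | intermediate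
11 | 4-benzyl-3-{[(2R,3R)-5-bromo-2-(4-hydroxy-3,5-dimethoxyphenyl)-7-methoxy-2,3-dihydrobenzofuran-3-yl]carbonyl}oxazolidin-2-one | COc1cc([C@@H]2Oc3c(OC)cc(Br)cc3[C@H]2C(=O)N4C(=O)OCC4Cc5ccccc5)cc(OC)c1O | intermediate
12 | 4-[(2R,3S)-5-bromo-3-(hydroxymethyl)-7-methoxy-2,3-dihydrobenzofuran-2-yl]-2,6-dimethoxyphenol | COc1cc([C@@H]2Oc3c(OC)cc(Br)cc3[C@H]2CO)cc(OC)c1O | intermediate
13 | (R)-4-benzyl-2-oxazolidinone | O=C1N[C@H](Cc2ccccc2)CO1 | starting material
14 | bromoacetyl bromide | BrCC(=O)Br | starting material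
15 | N-lithio-(R)-4-benzyl-2-oxazolidinone | [Li]N1[C@H](Cc2ccccc2)COC1=O | intermediate
16 | (R)-4-benzyl-3-(bromoacetyl)oxazolidin-2-one | O=C(CBr)N1C(=O)OC[C@H]1Cc1ccccc1 | intermediate
17 | ring C aryloxyacetyl (R)-imide, C3 hydroxymethyl free, (2R,3S) | COc1cc([C@@H]2Oc3c(OC)cc(Br)cc3[C@H]2CO)cc(OC)c1OCC(=O)N1C(=O)OC[C@H]1Cc1ccccc1 | intermediate
18 | TBS ether of 17 | COc1cc([C@@H]2Oc3c(OC)cc(Br)cc3[C@H]2CO[Si](C)(C)C(C)(C)C)cc(OC)c1OCC(=O)N1C(=O)OC[C@H]1Cc1ccccc1 | intermediate
19 | 4-bromo-2,6-dimethoxyphenol | COc1cc(Br)cc(OC)c1O | starting material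
20 | (R)-4-benzyl-3-[(4-bromo-2,6-dimethoxyphenoxy)acetyl]oxazolidin-2-one | COc1cc(Br)cc(OC)c1OCC(=O)N1C(=O)OC[C@H]1Cc1ccccc1 | intermediate
21 | vanillin | COc1cc(C=O)ccc1O | starting material
22 | 3-methoxy-4-(triisopropylsilyloxy)benzaldehyde | COc1cc(C=O)ccc1O[Si](C(C)C)(C(C)C)C(C)C | intermediate
23 | Z dibutylboron enolate of 20 | COc1cc(Br)cc(OC)c1O/C=C(\OB(CCCC)CCCC)N1C(=O)OC[C@H]1Cc1ccccc1 | intermediate
24 | (2R,3S) syn aldol imide of rings A and B | COc1cc([C@H](O)[C@H](C(=O)N2C(=O)OC[C@H]2Cc2ccccc2)Oc2c(OC)cc(Br)cc2OC)ccc1O[Si](C(C)C)(C(C)C)C(C)C | intermediate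
25 | (1S,2S) threo diol | COc1cc([C@H](O)[C@H](CO)Oc2c(OC)cc(Br)cc2OC)ccc1O[Si](C(C)C)(C(C)C)C(C)C | intermediate
26 | (1S,2S) threo alcohol, O9 TBS | COc1cc([C@H](O)[C@H](CO[Si](C)(C)C(C)(C)C)Oc2c(OC)cc(Br)cc2OC)ccc1O[Si](C(C)C)(C(C)C)C(C)C | intermediate
27 | (1R,2S) erythro 4-nitrobenzoate | COc1cc([C@@H](OC(=O)c2ccc(cc2)[N+](=O)[O-])[C@H](CO[Si](C)(C)C(C)(C)C)Oc2c(OC)cc(Br)cc2OC)ccc1O[Si](C(C)C)(C(C)C)C(C)C | intermediate
28 | (1R,2S) erythro alcohol | COc1cc([C@@H](O)[C@H](CO[Si](C)(C)C(C)(C)C)Oc2c(OC)cc(Br)cc2OC)ccc1O[Si](C(C)C)(C(C)C)C(C)C | intermediate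
29 | (1R,2S) bis-TBS ether, ring B bromide | COc1cc([C@@H](O[Si](C)(C)C(C)(C)C)[C@H](CO[Si](C)(C)C(C)(C)C)Oc2c(OC)cc(Br)cc2OC)ccc1O[Si](C(C)C)(C(C)C)C(C)C | intermediate
30 | ring B aryllithium from 29 | COc1cc([C@@H](O[Si](C)(C)C(C)(C)C)[C@H](CO[Si](C)(C)C(C)(C)C)Oc2c(OC)cc([Li])cc2OC)ccc1O[Si](C(C)C)(C(C)C)C(C)C | intermediate
31 | ring A–ring B aldehyde | COc1cc([C@@H](O[Si](C)(C)C(C)(C)C)[C@H](CO[Si](C)(C)C(C)(C)C)Oc2c(OC)cc(C=O)cc2OC)ccc1O[Si](C(C)C)(C(C)C)C(C)C | intermediate
32 | Z dibutylboron enolate of 18 | COc1cc([C@@H]2Oc3c(OC)cc(Br)cc3[C@H]2CO[Si](C)(C)C(C)(C)C)cc(OC)c1O/C=C(\OB(CCCC)CCCC)N1C(=O)OC[C@H]1Cc1ccccc1 | intermediate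
33 | four-ring syn aldol imide (7'S; C8' 2R in the imide) | COc1cc([C@@H](O[Si](C)(C)C(C)(C)C)[C@H](CO[Si](C)(C)C(C)(C)C)Oc2c(OC)cc([C@H](O)[C@H](C(=O)N6C(=O)OC[C@H]6Cc6ccccc6)Oc3c(OC)cc([C@@H]4Oc5c(OC)cc(Br)cc5[C@H]4CO[Si](C)(C)C(C)(C)C)cc3OC)cc2OC)ccc1O[Si](C(C)C)(C(C)C)C(C)C | intermediate
34 | (7'S,8'S) 7',9'-diol | COc1cc([C@@H](O[Si](C)(C)C(C)(C)C)[C@H](CO[Si](C)(C)C(C)(C)C)Oc2c(OC)cc([C@H](O)[C@H](CO)Oc3c(OC)cc([C@@H]4Oc5c(OC)cc(Br)cc5[C@H]4CO[Si](C)(C)C(C)(C)C)cc3OC)cc2OC)ccc1O[Si](C(C)C)(C(C)C)C(C)C | intermediate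
35 | (7'S,8'S) alcohol, O9' TBS | COc1cc([C@@H](O[Si](C)(C)C(C)(C)C)[C@H](CO[Si](C)(C)C(C)(C)C)Oc2c(OC)cc([C@H](O)[C@H](CO[Si](C)(C)C(C)(C)C)Oc3c(OC)cc([C@@H]4Oc5c(OC)cc(Br)cc5[C@H]4CO[Si](C)(C)C(C)(C)C)cc3OC)cc2OC)ccc1O[Si](C(C)C)(C(C)C)C(C)C | intermediate
36 | (7'R,8'S) 4-nitrobenzoate, ring D bromide | COc1cc([C@@H](O[Si](C)(C)C(C)(C)C)[C@H](CO[Si](C)(C)C(C)(C)C)Oc2c(OC)cc([C@@H](OC(=O)c6ccc(cc6)[N+](=O)[O-])[C@H](CO[Si](C)(C)C(C)(C)C)Oc3c(OC)cc([C@@H]4Oc5c(OC)cc(Br)cc5[C@H]4CO[Si](C)(C)C(C)(C)C)cc3OC)cc2OC)ccc1O[Si](C(C)C)(C(C)C)C(C)C | intermediate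
37 | N-methoxy-N-methylacrylamide | C=CC(=O)N(C)OC | starting material
38 | (E) Weinreb acrylamide on ring D | COc1cc([C@@H](O[Si](C)(C)C(C)(C)C)[C@H](CO[Si](C)(C)C(C)(C)C)Oc2c(OC)cc([C@@H](OC(=O)c6ccc(cc6)[N+](=O)[O-])[C@H](CO[Si](C)(C)C(C)(C)C)Oc3c(OC)cc([C@@H]4Oc5c(OC)cc(/C=C/C(=O)N(C)OC)cc5[C@H]4CO[Si](C)(C)C(C)(C)C)cc3OC)cc2OC)ccc1O[Si](C(C)C)(C(C)C)C(C)C | intermediate
39 | silyl-protected target (enal, C7'–OH free) | COc1cc([C@@H](O[Si](C)(C)C(C)(C)C)[C@H](CO[Si](C)(C)C(C)(C)C)Oc2c(OC)cc([C@@H](O)[C@H](CO[Si](C)(C)C(C)(C)C)Oc3c(OC)cc([C@@H]4Oc5c(OC)cc(/C=C/C=O)cc5[C@H]4CO[Si](C)(C)C(C)(C)C)cc3OC)cc2OC)ccc1O[Si](C(C)C)(C(C)C)C(C)C | intermediate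
40 | CNP0192639.1, (7R,8S,7'R,8'S; 2R,3S) | COc1cc([C@@H](O)[C@H](CO)Oc2c(OC)cc([C@@H](O)[C@H](CO)Oc3c(OC)cc([C@@H]4Oc5c(OC)cc(/C=C/C=O)cc5[C@H]4CO)cc3OC)cc2OC)ccc1O | target

**Step count**
Total step count: 24.
Longest linear sequence: 16 steps (steps 6, 9 and 11 to 24, from 13 to 40). The branch through the key step has 14 steps (1 to 5, 7, 8 and 18 to 24).

**Steps most likely to fail**

Step 4. β–β coupling of the imide, self-coupling of the bromophenol or further oxidation of the product phenol may outrun the cross-coupling, or the auxiliary may discriminate the Cβ faces poorly.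
- The fallback uses known reaction types only. C3–C3a is bought inside an arylacetic acid and C2–C3 is made by an aldol reaction.
- It sets out from 8. Allyl bromide/K2CO3 gives 1-allyloxy-4-bromo-2-methoxybenzene F1.
- Aromatic Claisen rearrangement (N,N-diethylaniline, 190 °C) moves the allyl group to the only free ortho carbon and gives 2-allyl-4-bromo-6-methoxyphenol F2.
- TBSCl/imidazole gives the silyl ether F3.
- OsO4 (cat.)/NaIO4 cleaves the alkene to the arylacetaldehyde F4, and Pinnick oxidation (NaClO2, NaH2PO4, 2-methyl-2-butene) gives the arylacetic acid F5.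
- Loading onto 13 (PivCl, Et3N; LiCl) gives the arylacetyl imide F6.
- An Evans syn aldol reaction (Bu2BOTf, Et3N) of F6 with 4-(tert-butyldimethylsilyloxy)-3,5-dimethoxybenzaldehyde F7 (from syringaldehyde, TBSCl, imidazole) gives the syn aldol adduct F8, in which the (R)-auxiliary fixes the future C3.
- LiBH4 gives the diol F9, and Bu4NF/AcOH frees both phenols to give the triol F10.
- A trace of TsOH in CH2Cl2 ionises the p-hydroxybenzylic alcohol to the quinone methide F11. The ring D phenol closes it 5-exo to the trans ring, and the route is rejoined at 12.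

Step 14. The activated, electron-rich benzylic alcohol may ionise before displacement, so that inversion is incomplete or elimination to the enol ether sets in.
- The fallback resets the carbinol by oxidation and chelation-controlled reduction.
- From 26, Dess–Martin periodinane gives the α-aryloxy ketone F12.
- Zn(BH4)2 in Et2O at −78 °C, with zinc bridging the carbonyl and aryloxy oxygens (Cram chelate), delivers hydride from the side of the C8 hydrogen to the erythro alcohol.
- The route is rejoined at 28, bypassing 27.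

Step 22. Oxidative addition into the electron-rich bromide of a large substrate may be slow, and forcing it may cost the benzylic ester.
- The fallback replaces the Heck reaction by a cross-coupling with a preformed vinyl boronate.
- From 36, i-Bu2AlH (CH2Cl2, −78 °C) first removes the ester to give the bromo alcohol F13.
- Suzuki–Miyaura coupling with (E)-2-(3,3-diethoxyprop-1-enyl)-4,4,5,5-tetramethyl-1,3,2-dioxaborolane (Pd(dppf)Cl2, K3PO4, dioxane–H2O, 60 °C) gives the enal diethyl acetal F14.
- PPTS in wet acetone unmasks the aldehyde, and the route is rejoined at 39.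

**Further compounds**
F1 | step 4 | 1-allyloxy-4-bromo-2-methoxybenzene | C=CCOc1ccc(Br)cc1OC
F2 | step 4 | 2-allyl-4-bromo-6-methoxyphenol | C=CCc1cc(Br)cc(OC)c1O
F3 | step 4 | (2-allyl-4-bromo-6-methoxyphenoxy)(tert-butyl)dimethylsilane | C=CCc1cc(Br)cc(OC)c1O[Si](C)(C)C(C)(C)C
F4 | step 4 | 2-[5-bromo-2-(tert-butyldimethylsilyloxy)-3-methoxyphenyl]acetaldehyde | O=CCc1cc(Br)cc(OC)c1O[Si](C)(C)C(C)(C)C
F5 | step 4 | 2-[5-bromo-2-(tert-butyldimethylsilyloxy)-3-methoxyphenyl]acetic acid | OC(=O)Cc1cc(Br)cc(OC)c1O[Si](C)(C)C(C)(C)C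
F6 | step 4 | (R)-4-benzyl-3-{2-[5-bromo-2-(tert-butyldimethylsilyloxy)-3-methoxyphenyl]acetyl}oxazolidin-2-one | O=C(Cc1cc(Br)cc(OC)c1O[Si](C)(C)C(C)(C)C)N1C(=O)OC[C@H]1Cc1ccccc1
F7 | step 4 | 4-(tert-butyldimethylsilyloxy)-3,5-dimethoxybenzaldehyde | COc1cc(C=O)cc(OC)c1O[Si](C)(C)C(C)(C)C
F8 | step 4 | (2R,3R) syn aldol imide of rings C and D | COc1cc(Br)cc([C@H]([C@@H](O)c2cc(OC)c(O[Si](C)(C)C(C)(C)C)c(OC)c2)C(=O)N2C(=O)OC[C@H]2Cc2ccccc2)c1O[Si](C)(C)C(C)(C)C
F9 | step 4 | (1R,2S)-2-[5-bromo-2-(tert-butyldimethylsilyloxy)-3-methoxyphenyl]-1-[4-(tert-butyldimethylsilyloxy)-3,5-dimethoxyphenyl]propane-1,3-diol | COc1cc(Br)cc([C@H]([C@@H](O)c2cc(OC)c(O[Si](C)(C)C(C)(C)C)c(OC)c2)CO)c1O[Si](C)(C)C(C)(C)C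
F10 | step 4 | (1R,2S)-2-(5-bromo-2-hydroxy-3-methoxyphenyl)-1-(4-hydroxy-3,5-dimethoxyphenyl)propane-1,3-diol | COc1cc(Br)cc([C@H]([C@@H](O)c2cc(OC)c(O)c(OC)c2)CO)c1O
F11 | step 4 | ring C p-quinone methide carrying the ring D phenol and CH2OH on Cβ | COc1cc(Br)cc([C@H](C=C2C=C(OC)C(=O)C(OC)=C2)CO)c1O
F12 | step 14 | (S)-2-(4-bromo-2,6-dimethoxyphenoxy)-3-(tert-butyldimethylsilyloxy)-1-[3-methoxy-4-(triisopropylsilyloxy)phenyl]propan-1-one | COc1cc(C(=O)[C@H](CO[Si](C)(C)C(C)(C)C)Oc2c(OC)cc(Br)cc2OC)ccc1O[Si](C(C)C)(C(C)C)C(C)C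
F13 | step 22 | (7'R,8'S) alcohol, ring D bromide | COc1cc([C@@H](O[Si](C)(C)C(C)(C)C)[C@H](CO[Si](C)(C)C(C)(C)C)Oc2c(OC)cc([C@@H](O)[C@H](CO[Si](C)(C)C(C)(C)C)Oc3c(OC)cc([C@@H]4Oc5c(OC)cc(Br)cc5[C@H]4CO[Si](C)(C)C(C)(C)C)cc3OC)cc2OC)ccc1O[Si](C(C)C)(C(C)C)C(C)C
F14 | step 22 | diethyl acetal of 39 | COc1cc([C@@H](O[Si](C)(C)C(C)(C)C)[C@H](CO[Si](C)(C)C(C)(C)C)Oc2c(OC)cc([C@@H](O)[C@H](CO[Si](C)(C)C(C)(C)C)Oc3c(OC)cc([C@@H]4Oc5c(OC)cc(/C=C/C(OCC)OCC)cc5[C@H]4CO[Si](C)(C)C(C)(C)C)cc3OC)cc2OC)ccc1O[Si](C(C)C)(C(C)C)C(C)C
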